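Monday's 0.35 equiv of reagent gave on average 35.5% of target, and I start from that pair of numbers.

| flask | substrate | reagent | remark | time |
|---|---|---|---|---|
| Wednesday's | 0.10 M | 0.70 equiv | run made earlier |  |
| Monday's | 0.10 M | 0.35 equiv | run made earlier |  |
| Friday's | 0.10 M | 1.4 equiv | run made earlier |  |
| north-east | 0.10 M | 0.700 equiv | everything together at the start | 2.5 h |
| south-west | 0.10 M (fed, over 1.0 h) | 0.700 equiv | all else is in the flask from the start; the feed brings no volume worth counting | 2.5 h |
| south-east | 0.10 M (in portions, 4, over 1.0 h) | 0.700 equiv | first portion at the start, last at 1.0 h | 2.5 h |
| north-west | 0.10 M | 0.700 equiv (fed, over 1.0 h) | all else is in the flask from the start; the feed brings no volume worth counting | 2.5 h |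

Wednesday's run (percent of the substrate charged)

| time / h | target / % | substrate / % |
|---|---|---|
| 0.200 | 65 | 5 |
| 0.500 | 68 | 5 |
| 1.00 | 70 | 8 |
| 2.50 | 63 | 9 |

Monday's run (percent of the substrate charged)

| time / min | target / % | substrate / % |
|---|---|---|
| 30.0 | 35 | 7 |
| 60.0 | 37 | 7 |
| 90.0 | 34 | 4 |
| 120 | 36 | 11 |

Friday's run (percent of the substrate charged)

| time / min | target / % | substrate / % |
|---|---|---|
| 15.0 | 95 | 0 |
| 40.0 | 101 | 0 |
| 80.0 | 100 | 5 |
| 120 | 100 | 3 |

(each reading ± 2 percentage points)



- the best flask by amount of target, in percent of the substrate charged; "all alike" if 1.5 percentage points covers them all (north-east / south-west / south-east / north-west / all alike)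
- amount of target at the end, in percent of the substrate charged, north-east
- amount of target at the end, in percent of the substrate charged, south-west
- amount of target at the end, in percent of the substrate charged, south-east
- amount of target at the end, in percent of the substrate charged, north-west

Dividing them gives ρ = 1.01, which I call the yield on reagent, meaning target as a fraction of the substrate charged per equivalent of reagent charged. Within the scatter, then, one reagent makes one target, and at 0.700 equiv I treat reagent as the limiting reagent.

My bound from above starts at the whole charge of substrate, 100 percent. But ρ times 0.700 equiv tightens it to 71.0%, and this ceiling rests on the reagent charge, which the flasks share. My bound from below comes from Wednesday's run, which has the same charges. Its lowest reading is 63%, but its mean is 66.5%, and taking off 2 percentage points as a margin gives a floor of 64.5%. That floor belongs to north-east, where everything goes in together. No earlier run was fed, so I give the fed flasks no floor.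

The forecast says 68% north-east, 68% south-west, 68% south-east and 67% north-west, hence all alike, since “order of addition hardly matters”. Its numbers lie inside my bracket, but my reckoning gives a range, and for the fed flasks only a ceiling.

The flasks give 67.6% north-east, 49.7% south-west, 54.0% south-east and 69.8% north-west, so north-west is best.

    2 substrate ⇌ resting dimer, settled at all times (K = 430 M⁻¹)
    substrate + reagent → target (k = 56.1 M⁻¹ min⁻¹)
    2 reagent → self-condensation product (k = 0.251 M⁻¹ min⁻¹)

North-west stands under the ceiling of 71.0%, at ρ = 0.997. South-west stands at ρ = 0.710, and its 49.7% of target is lower than the north-east floor of 64.5%, while 29.0% of its reagent charge stands as self-condensation product, two reagent in each. South-west has come to rest: at 2.50 h it holds 49.7% of target with 0% of its reagent left, and at 25.0 h the target reads 49.7%.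

A neighbour of north-west charged with 0.170 equiv of reagent should give ρ times that charge, 17.2%. The computed flask gives 17.0%.

(All runs stem from a simulated flask from invented constants, noise included.)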